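**Plan**

1. Locants (daucane numbering): the five-membered ring is C1 (quaternary, methyl C15), C2, C3, C4 (carbinol with isopropyl), C5 (ring-fusion CH); the seven-membered ring is C1, C5, C6 (ester carbinol), C7, C8 (methyl C14)=C9, C10 (ketone).
2. Retrosynthetic cuts, in order: aryl ester C–O at C6; C4–isopropyl (back to a C4 ketone); C10–C1; then the C6–C10 chain is taken off the five-membered ring (C8=C9 by ring-closing metathesis of an acrylate, C6–C7 by methallylboration, C5–C6 by formylation of a bought bromocyclopentenone).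
3. Enabling feature: C10=O and the C4 carbinol carbon are 1,4-related through C1–C5. With C4 as a ketone the five-membered ring is a 3-methylcyclopent-2-enone whose β-carbon is C1, and a C10 aldehyde is its acyl-anion partner. One carbene-catalysed conjugate acylation closes the seven-membered ring, creates quaternary C1 and the C5–H, and leaves the C4 carbonyl for the isopropyl group.
4. Forward order: five-membered ring bought; C6–C10 chain grown on it through a δ-lactone that is not in the target and only fixes the Z geometry of C8=C9; lactone opened to the Z-enal; seven-membered ring closed; isopropyl added at C4; ester made at C6.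
5. Stereochemistry: C6 from reagent-controlled allylboration; C1 relayed from C6 by allylic 1,3-strain in the ring closure; C5 from syn proton delivery in the same step (trans fusion); C4 from addition to the ketone face anti to the C5–C6 bond and C15.

Key step: step 10

**Route**

Step 1
Reactants: 1 2-bromo-3-methylcyclopent-2-en-1-one
Product: 2 6-bromo-7-methyl-1,4-dioxaspiro[4.4]non-6-ene
Conditions: HOCH2CH2OH, p-TsOH·H2O (cat.), benzene, reflux, Dean–Stark
Reagents that add atoms: ethylene glycol, OCCO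
Why: Acid-catalysed ketalization with azeotropic removal of water masks the ketone so that the vinyl bromide can serve as an α-ketovinyl anion equivalent, and the bromine keeps the C=C bond in place.

Step 2
Reactants: 2 6-bromo-7-methyl-1,4-dioxaspiro[4.4]non-6-ene
Product: 4 7-methyl-1,4-dioxaspiro[4.4]non-6-ene-6-carbaldehyde, via vinyllithium 3 (not isolated)
Conditions: n-BuLi, THF, −78 °C; DMF, −78 → 0 °C; H2O
Reagents that add atoms: N,N-dimethylformamide, CN(C)C=O
Why: Bromine–lithium exchange gives the vinyllithium, which is formylated by DMF (Bouveault-type formylation) and releases the aldehyde (future C6) on aqueous quench.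

Step 3
Reactants: 4 7-methyl-1,4-dioxaspiro[4.4]non-6-ene-6-carbaldehyde
Product: 6 (1S)-3-methyl-1-(7-methyl-1,4-dioxaspiro[4.4]non-6-en-6-yl)but-3-en-1-ol, via borinate ester 5 (not isolated)
Conditions: (−)-Ipc2BOMe, CH2=C(CH3)CH2MgCl, Et2O, 0 → 23 °C; then 4, −78 °C; then NaOH, H2O2, 0 → 23 °C
Reagents that add atoms: 2-methylallylmagnesium chloride, CC(=C)C[Mg]Cl
Why: Brown asymmetric allylboration through a chair-like six-membered transition state, in which the reagent derived from (+)-α-pinene should add the 2-methylallyl group to the Si face of the aldehyde and so set C6 as S; alkaline peroxide then cleaves the borinate.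

Step 4
Reactants: 6 (1S)-3-methyl-1-(7-methyl-1,4-dioxaspiro[4.4]non-6-en-6-yl)but-3-en-1-ol
Product: 7 (1S)-3-methyl-1-(7-methyl-1,4-dioxaspiro[4.4]non-6-en-6-yl)but-3-en-1-yl prop-2-enoate
Conditions: CH2=CHCOCl, i-Pr2NEt, DMAP (cat.), CH2Cl2, −78 → 0 °C
Reagents that add atoms: acryloyl chloride, C=CC(=O)Cl
Why: DMAP-catalysed O-acylation of the secondary alcohol under basic conditions that spare the acid-labile ketal; the acrylate supplies C9 and C10.

Step 5
Reactants: 7 (1S)-3-methyl-1-(7-methyl-1,4-dioxaspiro[4.4]non-6-en-6-yl)but-3-en-1-yl prop-2-enoate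
Product: 8 (6S)-4-methyl-6-(7-methyl-1,4-dioxaspiro[4.4]non-6-en-6-yl)-5,6-dihydro-2H-pyran-2-one
Conditions: second-generation Grubbs catalyst RuCl2(=CHPh)(PCy3)(H2IMes) (5 mol %), CH2Cl2 (0.005 M), 40 °C
Reagents that add atoms: none
Why: Ring-closing metathesis of the acrylate with the 1,1-disubstituted alkene gives the six-membered unsaturated lactone with loss of ethene; the tetrasubstituted ring alkene is inert and the temporary lactone ring forces C8=C9 into the Z geometry.

Step 6
Reactants: 8 (6S)-4-methyl-6-(7-methyl-1,4-dioxaspiro[4.4]non-6-en-6-yl)-5,6-dihydro-2H-pyran-2-one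
Product: 9 (2Z,5S)-5-hydroxy-N-methoxy-N,3-dimethyl-5-(7-methyl-1,4-dioxaspiro[4.4]non-6-en-6-yl)pent-2-enamide
Conditions: MeNH(OMe)·HCl, AlMe3, CH2Cl2, 0 → 23 °C; aq. Rochelle salt
Reagents that add atoms: N,O-dimethylhydroxylamine hydrochloride, CNOC.Cl
Why: Weinreb aminolysis of the lactone by the aluminium amide made in the flask opens the ring at the acyl carbon without touching the Z alkene; the hydroxy amide is silylated without delay to prevent relactonization.

Step 7
Reactants: 9 (2Z,5S)-5-hydroxy-N-methoxy-N,3-dimethyl-5-(7-methyl-1,4-dioxaspiro[4.4]non-6-en-6-yl)pent-2-enamide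
Product: 10 (2Z,5S)-5-[(tert-butyldimethylsilyl)oxy]-N-methoxy-N,3-dimethyl-5-(7-methyl-1,4-dioxaspiro[4.4]non-6-en-6-yl)pent-2-enamide
Conditions: TBSOTf, 2,6-lutidine, CH2Cl2, −78 °C
Reagents that add atoms: tert-butyldimethylsilyl trifluoromethanesulfonate, CC(C)(C)[Si](C)(C)OS(=O)(=O)C(F)(F)F
Why: Silylation of the hindered secondary alcohol with the silyl triflate and a hindered base protects C6–OH for the hydride, carbene and organometallic steps.

Step 8
Reactants: 10 (2Z,5S)-5-[(tert-butyldimethylsilyl)oxy]-N-methoxy-N,3-dimethyl-5-(7-methyl-1,4-dioxaspiro[4.4]non-6-en-6-yl)pent-2-enamide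
Product: 11 (2Z,5S)-5-[(tert-butyldimethylsilyl)oxy]-3-methyl-5-(7-methyl-1,4-dioxaspiro[4.4]non-6-en-6-yl)pent-2-enal
Conditions: i-Bu2AlH, THF, −78 °C; aq. Rochelle salt
Reagents that add atoms: none
Why: Weinreb amide reduction stops at the aldehyde because the chelated tetrahedral aluminium adduct collapses only on work-up, and the Z geometry should be kept at −78 °C.

Step 9
Reactants: 11 (2Z,5S)-5-[(tert-butyldimethylsilyl)oxy]-3-methyl-5-(7-methyl-1,4-dioxaspiro[4.4]non-6-en-6-yl)pent-2-enal
Product: 12 (2Z,5S)-5-[(tert-butyldimethylsilyl)oxy]-3-methyl-5-(2-methyl-5-oxocyclopent-1-en-1-yl)pent-2-enal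
Conditions: pyridinium p-toluenesulfonate (cat.), acetone–H2O, 23 °C
Reagents that add atoms: water, O
Why: Mild acid-catalysed hydrolysis of the allylic dioxolane unveils the cyclopentenone, while the silyl ether and the Z-enal should survive the weakly acidic conditions.

Step 10
Reactants: 12 (2Z,5S)-5-[(tert-butyldimethylsilyl)oxy]-3-methyl-5-(2-methyl-5-oxocyclopent-1-en-1-yl)pent-2-enal
Product: 13 (3aS,4S,8aS)-4-[(tert-butyldimethylsilyl)oxy]-6,8a-dimethyl-1,2,3a,4,5,8a-hexahydroazulene-3,8-dione (trans-fused)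
Conditions: 2-(pentafluorophenyl)-6,7-dihydro-5H-pyrrolo[2,1-c][1,2,4]triazol-2-ium tetrafluoroborate (20 mol %), KN(SiMe3)2 (20 mol %), toluene (0.02 M), 23 → 60 °C
Reagents that add atoms: none
Why: Proposed new method: the free carbene adds to the C10 aldehyde and proton transfer gives the Breslow intermediate (an acyl-anion equivalent), which adds through C10 to C1, the β-carbon of the 3-methylcyclopent-2-enone; the resulting enol is protonated at C5 and the catalyst is expelled to give the C10 ketone. The closest known reaction type is the intramolecular Stetter reaction of aldehydes with β,β-disubstituted Michael acceptors, which forms quaternary centres in five- and six-membered rings; new here are the seven-membered ring closure and the enal donor. The ring closes in a 7-endo-trig mode (C1 and C5 both end up in the new ring), helped by the Z C8=C9 bond and the sp2 atoms C10, C5 and C1, which leave few rotatable bonds in the chain. C1 is controlled by C6: allylic 1,3-strain places the C6–H in the enone plane next to the C15 methyl, so the C7–C10 chain lies on one face and delivers C10 to that face; C5 is set by proton transfer from the hydroxyl of the tetrahedral adduct to the same face (syn addition of acyl and H across C1=C5), which should give the trans ring fusion. The step needs acyl-anion reactivity at C10 in preference to homoenolate reactivity at C8, and 1,4- in preference to 1,2-addition: C8 is fully substituted and could reach C1 or C5 only by a 5-endo or 4-exo closure, and addition to the C4 carbonyl (crossed benzoin) is reversible whereas the conjugate addition is not.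

Step 11
Reactants: 13 (3aS,4S,8aS)-4-[(tert-butyldimethylsilyl)oxy]-6,8a-dimethyl-1,2,3a,4,5,8a-hexahydroazulene-3,8-dione
Product: 14 (3R,3aS,4S,8aS)-4-[(tert-butyldimethylsilyl)oxy]-3-hydroxy-6,8a-dimethyl-3-(propan-2-yl)-2,3,3a,4,5,8a-hexahydroazulen-8(1H)-one
Conditions: i-PrMgCl, CeCl3, THF, −78 °C; aq. NH4Cl
Reagents that add atoms: isopropylmagnesium chloride, CC(C)[Mg]Cl
Why: Organocerium 1,2-addition (Imamoto conditions) should take place at the non-conjugated cyclopentanone C4 in preference to the conjugated C10 ketone next to quaternary C1, from the ring face anti to the adjacent C5–C6 bond and the C15 methyl, which places the C4–OH cis to the angular methyl.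

Step 12
Reactants: 14 (3R,3aS,4S,8aS)-4-[(tert-butyldimethylsilyl)oxy]-3-hydroxy-6,8a-dimethyl-3-(propan-2-yl)-2,3,3a,4,5,8a-hexahydroazulen-8(1H)-one
Product: 15 (3R,3aS,4S,8aS)-3,4-dihydroxy-6,8a-dimethyl-3-(propan-2-yl)-2,3,3a,4,5,8a-hexahydroazulen-8(1H)-one
Conditions: Bu4NF, THF, 0 → 23 °C
Reagents that add atoms: none
Why: Fluoride-mediated desilylation frees C6–OH; neither hydroxyl is β to a carbonyl, so no retro-aldol or elimination pathway is open.

Step 13
Reactants: 15 (3R,3aS,4S,8aS)-3,4-dihydroxy-6,8a-dimethyl-3-(propan-2-yl)-2,3,3a,4,5,8a-hexahydroazulen-8(1H)-one; 16 4-(acetyloxy)benzoic acid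
Product: 17 (3R,3aS,4S,8aS)-3-hydroxy-6,8a-dimethyl-8-oxo-3-(propan-2-yl)-1,2,3,3a,4,5,8,8a-octahydroazulen-4-yl 4-(acetyloxy)benzoate
Conditions: DCC, DMAP (cat.), CH2Cl2, 0 → 23 °C
Reagents that add atoms: none
Why: Steglich esterification should acylate the secondary C6–OH selectively, because the tertiary C4–OH does not react under these conditions.

Step 14
Reactants: 17 (3R,3aS,4S,8aS)-3-hydroxy-6,8a-dimethyl-8-oxo-3-(propan-2-yl)-1,2,3,3a,4,5,8,8a-octahydroazulen-4-yl 4-(acetyloxy)benzoate
Product: 18 (3R,3aS,4S,8aS)-3-hydroxy-6,8a-dimethyl-8-oxo-3-(propan-2-yl)-1,2,3,3a,4,5,8,8a-octahydroazulen-4-yl 4-hydroxybenzoate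
Conditions: K2CO3 (0.2 equiv), MeOH, 0 °C
Reagents that add atoms: none
Why: Base-catalysed methanolysis cleaves the phenyl acetate much faster than the hindered secondary alkyl benzoate and should release the phenol of the target.

**Compound list**

1 | 2-bromo-3-methylcyclopent-2-en-1-one | CC1=C(Br)C(=O)CC1 | starting material
2 | 6-bromo-7-methyl-1,4-dioxaspiro[4.4]non-6-ene | CC1=C(Br)C2(CC1)OCCO2 | intermediate
3 | (7-methyl-1,4-dioxaspiro[4.4]non-6-en-6-yl)lithium | CC1=C([Li])C2(CC1)OCCO2 | intermediate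
4 | 7-methyl-1,4-dioxaspiro[4.4]non-6-ene-6-carbaldehyde | CC1=C(C=O)C2(CC1)OCCO2 | intermediate
5 | (1S)-3-methyl-1-(7-methyl-1,4-dioxaspiro[4.4]non-6-en-6-yl)but-3-en-1-yl diisopinocampheylborinate | CC1=C([C@@H](OB([C@@H]3C[C@@H]4C[C@H]([C@H]3C)C4(C)C)[C@@H]3C[C@@H]4C[C@H]([C@H]3C)C4(C)C)CC(C)=C)C2(CC1)OCCO2 | intermediate
6 | (1S)-3-methyl-1-(7-methyl-1,4-dioxaspiro[4.4]non-6-en-6-yl)but-3-en-1-ol | CC1=C([C@@H](O)CC(C)=C)C2(CC1)OCCO2 | intermediate
7 | (1S)-3-methyl-1-(7-methyl-1,4-dioxaspiro[4.4]non-6-en-6-yl)but-3-en-1-yl prop-2-enoate | CC1=C([C@@H](OC(=O)C=C)CC(C)=C)C2(CC1)OCCO2 | intermediate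
8 | (6S)-4-methyl-6-(7-methyl-1,4-dioxaspiro[4.4]non-6-en-6-yl)-5,6-dihydro-2H-pyran-2-one | CC1=C([C@@H]3CC(C)=CC(=O)O3)C2(CC1)OCCO2 | intermediate
9 | (2Z,5S)-5-hydroxy-N-methoxy-N,3-dimethyl-5-(7-methyl-1,4-dioxaspiro[4.4]non-6-en-6-yl)pent-2-enamide | CC1=C([C@@H](O)C/C(C)=C\C(=O)N(C)OC)C2(CC1)OCCO2 | intermediate
10 | (2Z,5S)-5-[(tert-butyldimethylsilyl)oxy]-N-methoxy-N,3-dimethyl-5-(7-methyl-1,4-dioxaspiro[4.4]non-6-en-6-yl)pent-2-enamide | CC1=C([C@@H](O[Si](C)(C)C(C)(C)C)C/C(C)=C\C(=O)N(C)OC)C2(CC1)OCCO2 | intermediate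
11 | (2Z,5S)-5-[(tert-butyldimethylsilyl)oxy]-3-methyl-5-(7-methyl-1,4-dioxaspiro[4.4]non-6-en-6-yl)pent-2-enal | CC1=C([C@@H](O[Si](C)(C)C(C)(C)C)C/C(C)=C\C=O)C2(CC1)OCCO2 | intermediate
12 | (2Z,5S)-5-[(tert-butyldimethylsilyl)oxy]-3-methyl-5-(2-methyl-5-oxocyclopent-1-en-1-yl)pent-2-enal | CC1=C([C@@H](O[Si](C)(C)C(C)(C)C)C/C(C)=C\C=O)C(=O)CC1 | intermediate
13 | (3aS,4S,8aS)-4-[(tert-butyldimethylsilyl)oxy]-6,8a-dimethyl-1,2,3a,4,5,8a-hexahydroazulene-3,8-dione | CC1=CC(=O)[C@@]2(C)CCC(=O)[C@@H]2[C@@H](O[Si](C)(C)C(C)(C)C)C1 | intermediate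
14 | (3R,3aS,4S,8aS)-4-[(tert-butyldimethylsilyl)oxy]-3-hydroxy-6,8a-dimethyl-3-(propan-2-yl)-2,3,3a,4,5,8a-hexahydroazulen-8(1H)-one | CC1=CC(=O)[C@@]2(C)CC[C@@](O)(C(C)C)[C@@H]2[C@@H](O[Si](C)(C)C(C)(C)C)C1 | intermediate
15 | (3R,3aS,4S,8aS)-3,4-dihydroxy-6,8a-dimethyl-3-(propan-2-yl)-2,3,3a,4,5,8a-hexahydroazulen-8(1H)-one | CC1=CC(=O)[C@@]2(C)CC[C@@](O)(C(C)C)[C@@H]2[C@@H](O)C1 | intermediate
16 | 4-(acetyloxy)benzoic acid | CC(=O)Oc1ccc(cc1)C(=O)O | starting material
17 | (3R,3aS,4S,8aS)-3-hydroxy-6,8a-dimethyl-8-oxo-3-(propan-2-yl)-1,2,3,3a,4,5,8,8a-octahydroazulen-4-yl 4-(acetyloxy)benzoate | CC1=CC(=O)[C@@]2(C)CC[C@@](O)(C(C)C)[C@@H]2[C@@H](OC(=O)c2ccc(OC(C)=O)cc2)C1 | intermediate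
18 | (3R,3aS,4S,8aS)-3-hydroxy-6,8a-dimethyl-8-oxo-3-(propan-2-yl)-1,2,3,3a,4,5,8,8a-octahydroazulen-4-yl 4-hydroxybenzoate | CC1=CC(=O)[C@@]2(C)CC[C@@](O)(C(C)C)[C@@H]2[C@@H](OC(=O)c2ccc(O)cc2)C1 | target

**Summary**

Total step count: 14. Longest linear sequence: 14 steps (1 to 18).

**Steps most likely to fail**

1. Step 10 (proposed new method). The carbene-bound donor may be too bulky to form the bond at the fully substituted C1. The Breslow intermediate may be diverted by protonation at C8 (redox path to a saturated acyl azolium) or rest as the crossed-benzoin adduct at C4. Base may also erode the C5 configuration or trigger β-elimination of the C6 silyloxy group. Fallback with known chemistry, an acyl radical cyclization, sets out from 12 and comes back at 13. Pinnick oxidation of 12 (NaClO2, NaH2PO4, 2-methylbut-2-ene, t-BuOH–H2O) should give the Z-enoic acid F1. PhSeSePh and PBu3 in CH2Cl2 should convert it into the phenyl selenoester F2. Slow addition of Bu3SnH with AIBN in refluxing benzene (0.005 M) generates the α,β-unsaturated acyl radical, which should close 7-endo onto C1 of the enone; hydrogen-atom transfer to the C5 radical returns to 13. In this variant C5 is set by intermolecular hydrogen delivery under steric control and not by the internal proton shuttle.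

2. Step 11. The basic secondary organometallic may enolize C4 toward C5 with β-elimination of the C6 silyloxy group, reduce the ketone by β-hydride transfer, or add at C10. Fallback from 13 back to 14: 2-propenylmagnesium bromide with CeCl3 in THF at −78 °C (an sp2 nucleophile that is smaller, less basic and cannot transfer hydride) should give the isopropenyl carbinol F3. Hydrogenation with RhCl(PPh3)3 under H2 in benzene should reduce only the 1,1-disubstituted alkene and leave the trisubstituted enone, giving 14.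

3. Step 9. The Z-enal may isomerize to the E-enal under acid (the E isomer cannot reach C1), or the silyl ether may be partly lost. Fallback from 8 back to 12, in which the aldehyde is made last under neutral conditions: excess i-Bu2AlH in CH2Cl2 (−78 → 0 °C) should reduce lactone 8 to the Z-enediol F4. TBSOTf and 2,6-lutidine should give the bis-silyl ether F5. Pyridinium p-toluenesulfonate in MeOH followed by water should cleave the primary allylic silyl ether and the ketal to give the keto allylic alcohol F6. MnO2 in CH2Cl2 should oxidize the Z-allylic alcohol to 12 without touching the geometry.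

**Further compounds**

F1 | step 10 | (2Z,5S)-5-[(tert-butyldimethylsilyl)oxy]-3-methyl-5-(2-methyl-5-oxocyclopent-1-en-1-yl)pent-2-enoic acid | CC1=C([C@@H](O[Si](C)(C)C(C)(C)C)C/C(C)=C\C(O)=O)C(=O)CC1
F2 | step 10 | Se-phenyl (2Z,5S)-5-[(tert-butyldimethylsilyl)oxy]-3-methyl-5-(2-methyl-5-oxocyclopent-1-en-1-yl)pent-2-eneselenoate | CC1=C([C@@H](O[Si](C)(C)C(C)(C)C)C/C(C)=C\C(=O)[Se]c2ccccc2)C(=O)CC1
F3 | step 11 | (3S,3aS,4S,8aS)-4-[(tert-butyldimethylsilyl)oxy]-3-hydroxy-6,8a-dimethyl-3-(prop-1-en-2-yl)-2,3,3a,4,5,8a-hexahydroazulen-8(1H)-one | CC1=CC(=O)[C@@]2(C)CC[C@@](O)(C(C)=C)[C@@H]2[C@@H](O[Si](C)(C)C(C)(C)C)C1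
F4 | step 9 | (2Z,5S)-3-methyl-5-(7-methyl-1,4-dioxaspiro[4.4]non-6-en-6-yl)pent-2-ene-1,5-diol | CC1=C([C@@H](O)C/C(C)=C\CO)C2(CC1)OCCO2
F5 | step 9 | (2Z,5S)-1,5-bis[(tert-butyldimethylsilyl)oxy]-3-methyl-5-(7-methyl-1,4-dioxaspiro[4.4]non-6-en-6-yl)pent-2-ene | CC1=C([C@@H](O[Si](C)(C)C(C)(C)C)C/C(C)=C\CO[Si](C)(C)C(C)(C)C)C2(CC1)OCCO2
F6 | step 9 | 2-[(1S,3Z)-1-[(tert-butyldimethylsilyl)oxy]-5-hydroxy-3-methylpent-3-en-1-yl]-3-methylcyclopent-2-en-1-one | CC1=C([C@@H](O[Si](C)(C)C(C)(C)C)C/C(C)=C\CO)C(=O)CC1
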